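The butenolide ring (O–C12(=O)–C11=C7–C6; germacrane numbering, C1 = ring ketone) is annulated in one operation onto an acyclic α-chloro ketone, C7(=O)–C6HCl–CH=CH2. C6 is allylic and α to the C7 carbonyl, so a cesium 2-phosphonocarboxylate displaces chloride there with inversion (O–C6 bond, C6 stereocenter), and the tethered phosphonate then olefinates the C7 ketone (C11=C7 bond, Horner–Wadsworth–Emmons). The acid already carries C13–OAc. The chloro ketone is assembled from (R)-linalool (C10), an organocatalytic α-oxyamination (C8) and an asymmetric γ-chloroallylboration (C6); ring-closing metathesis at C4=C5 then forms the ten-membered ring.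

Key step: step 12

Remark on the chemistry: atom labels follow germacrane numbering (C1 ring ketone, C4=C5 ring alkene, C6 lactone CH–O, C7=C11 lactone alkene, C8 CH–O-methacrylate, C10 C(CH3)OAc, C12 lactone C=O, C13 CH2OAc). Stereocenters that a later step destroys (C1 in 2 and 3, the trioxolane carbon in 6, C7 in 9, C11 in 12–15) are carried as mixtures or as the expected major isomer.

Step 1
Reactants: 1 (R)-(−)-linalool
Product: 2 (2R)-6-methyl-2-(oxiran-2-yl)hept-5-en-2-ol (both oxirane epimers)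
Conditions: VO(acac)2 (2 mol%), t-BuOOH (1.3 equiv, decane), CH2Cl2, 0 → 23 °C
Reagents that add atoms: tert-butyl hydroperoxide CC(C)(C)OO
Why: Hydroxyl-directed vanadium-catalysed epoxidation, in which the tertiary allylic alcohol delivers the peroxide oxygen to the adjacent vinyl group and the remote trisubstituted alkene is left alone; the new oxirane stereocenter is of no consequence because C1 becomes a ketone in step 3.

Step 2
Reactants: 2 (2R)-6-methyl-2-(oxiran-2-yl)hept-5-en-2-ol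
Product: 3 (6R)-2,6,10-trimethylundeca-1,9-diene-5,6-diol (both C5 epimers)
Conditions: 2-methylallylmagnesium chloride (2.5 equiv), CuI (10 mol%), THF, −40 → 0 °C; aq. NH4Cl
Reagents that add atoms: 2-methylallylmagnesium chloride C=C(C)C[Mg]Cl
Why: Copper-catalysed SN2 opening of the epoxide at its terminal carbon (C2) by the allylic Grignard reagent, after the first equivalent has deprotonated the tertiary alcohol; this installs C3, C4 and the 1,1-disubstituted alkene for the later metathesis.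

Step 3
Reactants: 3 (6R)-2,6,10-trimethylundeca-1,9-diene-5,6-diol
Product: 4 (6R)-6-hydroxy-2,6,10-trimethylundeca-1,9-dien-5-one
Conditions: (COCl)2, DMSO, CH2Cl2, −78 °C; Et3N, −78 → 0 °C
Reagents that add atoms: none
Why: Swern oxidation converts only the secondary C1 alcohol (the tertiary C10 alcohol cannot be oxidised) and does not cleave the 1,2-diol.

Step 4
Reactants: 4 (6R)-6-hydroxy-2,6,10-trimethylundeca-1,9-dien-5-one
Product: 5 (6R)-2,6,10-trimethyl-5-oxoundeca-1,9-dien-6-yl acetate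
Conditions: Ac2O, DMAP (0.3 equiv), Et3N, CH2Cl2, 40 °C
Reagents that add atoms: acetic anhydride CC(=O)OC(C)=O
Why: DMAP-catalysed acylation of the tertiary α-ketol installs the C10 acetate of the target, which also prevents lactol formation with the C7 aldehyde made next.

Step 5
Reactants: 5 (6R)-2,6,10-trimethyl-5-oxoundeca-1,9-dien-6-yl acetate
Product: 7 (4R)-4,8-dimethyl-1,5-dioxonon-8-en-4-yl acetate, via ozonide 6 (not isolated)
Conditions: O3 (about 1 equiv, Sudan Red 7B end point), CH2Cl2, −78 °C; then Me2S, −78 → 23 °C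
Reagents that add atoms: ozone [O-][O+]=O
Why: Ozonolysis is expected to take the electron-rich trisubstituted alkene first (the dye is consumed only after it), so the 1,1-disubstituted alkene survives; Me2S reduces the ozonide to the C7 aldehyde and acetone.

Step 6
Reactants: 7 (4R)-4,8-dimethyl-1,5-dioxonon-8-en-4-yl acetate
Product: 8 (2S,4R)-4,8-dimethyl-1,5-dioxo-2-[(2,2,6,6-tetramethylpiperidin-1-yl)oxy]non-8-en-4-yl acetate
Conditions: TEMPO (1.2 equiv), CuCl2·2H2O (10 mol%), (5S)-5-benzyl-2,2,3-trimethylimidazolidin-4-one trifluoroacetate (20 mol%), air, acetone, −10 °C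
Reagents that add atoms: TEMPO CC1(C)CCCC(C)(C)N1[O]
Why: Organocatalytic α-oxyamination of the aldehyde (enamine catalysis combined with CuCl2/TEMPO), in which the chiral imidazolidinone enamine is trapped at C8 on its unshielded face, so the catalyst antipode sets C8 as S (the (5R) catalyst is taken should the first run show the opposite sense); the alkoxyamine then serves as the protecting group of the C8 oxygen.

Step 7
Reactants: 8 (2S,4R)-4,8-dimethyl-1,5-dioxo-2-[(2,2,6,6-tetramethylpiperidin-1-yl)oxy]non-8-en-4-yl acetate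
Product: 9 (3S,4S,5S,7R)-3-chloro-4-hydroxy-7,11-dimethyl-8-oxo-5-[(2,2,6,6-tetramethylpiperidin-1-yl)oxy]dodeca-1,11-dien-7-yl acetate
Conditions: allyl chloride, (+)-Ipc2BOMe, LiN(c-C6H11)2 (from (c-C6H11)2NH and n-BuLi), Et2O–THF, −95 °C; BF3·OEt2; then 8, −95 °C; 30% H2O2, pH 7 phosphate buffer, 0 °C
Reagents that add atoms: allyl chloride C=CCCl (delivered as (Z)-γ-chloroallyldiisopinocampheylborane made in the flask)
Why: Asymmetric γ-chloroallylboration through a chair six-membered transition state, in which the (Z)-borane gives the syn chlorohydrin and the isopinocampheyl groups from (+)-Ipc2BOMe are expected to direct addition to the Re face of the aldehyde, fixing C6 as S under reagent control; the C7 carbinol configuration is irrelevant and the hindered C1 ketone should not react at −95 °C.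

Step 8
Reactants: 9 (3S,4S,5S,7R)-3-chloro-4-hydroxy-7,11-dimethyl-8-oxo-5-[(2,2,6,6-tetramethylpiperidin-1-yl)oxy]dodeca-1,11-dien-7-yl acetate
Product: 10 (3S,5S,7R)-3-chloro-7,11-dimethyl-4,8-dioxo-5-[(2,2,6,6-tetramethylpiperidin-1-yl)oxy]dodeca-1,11-dien-7-yl acetate
Conditions: Dess–Martin periodinane (1.5 equiv), NaHCO3, CH2Cl2, 0 °C
Reagents that add atoms: none
Why: Dess–Martin oxidation under buffered, non-basic conditions should give the α-chloro ketone without epimerising C6 or C8 and without touching the alkoxyamine.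

Step 9
Reactants: 11 tert-butyl 2-(diethoxyphosphoryl)acetate
Product: 12 tert-butyl 2-(diethoxyphosphoryl)-3-hydroxypropanoate (racemic)
Conditions: (CH2O)n (1.1 equiv), piperidine (10 mol%), THF, 50 °C
Reagents that add atoms: formaldehyde (as paraformaldehyde) C=O
Why: Amine-catalysed hydroxymethylation (aldol addition to formaldehyde) of the active methylene, in which the adduct is protonated by the piperidinium ion faster than it can eliminate phosphate.

Step 10
Reactants: 12 tert-butyl 2-(diethoxyphosphoryl)-3-hydroxypropanoate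
Product: 13 tert-butyl 3-acetoxy-2-(diethoxyphosphoryl)propanoate (racemic)
Conditions: Ac2O (1.5 equiv), pyridine, CH2Cl2, 0 °C
Reagents that add atoms: acetic anhydride CC(=O)OC(C)=O
Why: Acylation of the primary alcohol under conditions too weakly basic to trigger β-elimination to the phosphonoacrylate.

Step 11
Reactants: 13 tert-butyl 3-acetoxy-2-(diethoxyphosphoryl)propanoate
Product: 14 3-acetoxy-2-(diethoxyphosphoryl)propanoic acid (racemic)
Conditions: CF3CO2H–CH2Cl2 (1:2), 0 → 23 °C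
Reagents that add atoms: none
Why: Acidolysis of the tert-butyl ester (loss of isobutene) leaves the diethyl phosphonate and the primary acetate intact and avoids any base.

Step 12
Reactants: 10 (3S,5S,7R)-3-chloro-7,11-dimethyl-4,8-dioxo-5-[(2,2,6,6-tetramethylpiperidin-1-yl)oxy]dodeca-1,11-dien-7-yl acetate; 14 3-acetoxy-2-(diethoxyphosphoryl)propanoic acid
Product: 16 {(5R)-4-[(1S,3R)-3-acetoxy-3,7-dimethyl-4-oxo-1-[(2,2,6,6-tetramethylpiperidin-1-yl)oxy]oct-7-en-1-yl]-5-ethenyl-2-oxo-2,5-dihydrofuran-3-yl}methyl acetate, via phosphonoacetate ester 15 (not isolated)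
Conditions: 14 (1.3 equiv), Cs2CO3 (0.65 equiv), DMF, 0 °C; add 10, 0 → 23 °C; then LiCl (3 equiv), i-Pr2NEt (2 equiv), LiOAc (1 equiv), MeCN, 0 → 23 °C
Reagents that add atoms: none
Why: The cesium carboxylate of 14 displaces chloride at C6 of 10 by SN2, a site activated by both the adjacent C7 carbonyl and the vinyl group, forming the O–C6 bond with inversion (6S to 6R) to give ester 15; LiCl/i-Pr2NEt then generates the lithium-chelated phosphonate carbanion at C11, which adds to the C7 ketone and eliminates diethyl phosphate through the oxaphosphetane to form C11=C7. The closest known reaction type is the one-flask butenolide synthesis from α-halo ketones and dialkylphosphonoacetic acid salts (carboxylate alkylation, then intramolecular Horner–Wadsworth–Emmons olefination under Masamune–Roush conditions). The only ring closed is the five-membered lactone (O, C12, C11, C7, C6), by 5-exo-trig attack of C11 on the C7 carbonyl. The one stereocenter set, C6, is controlled by stereospecific inversion of the reagent-defined chloride, while C8 and C10 are not touched and the C11 center of 14 is destroyed. The step needs SN2 at C6 over SN2′ attack and over chloride-exchange epimerisation, which the α-keto activation and the precipitation of CsCl should secure, and olefination at C7 and not at the C1 ketone, which five- against nine-membered ring formation secures. β-Elimination of acetate from the C11 carbanion is expected to be reversible in the acetate-buffered medium, so the irreversible olefination drains the equilibrium, and the mild amine base spares the base-sensitive γ-vinyl butenolide.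

Step 13
Reactants: 16 {(5R)-4-[(1S,3R)-3-acetoxy-3,7-dimethyl-4-oxo-1-[(2,2,6,6-tetramethylpiperidin-1-yl)oxy]oct-7-en-1-yl]-5-ethenyl-2-oxo-2,5-dihydrofuran-3-yl}methyl acetate
Product: 17 {(5R)-4-[(1S,3R)-3-acetoxy-1-hydroxy-3,7-dimethyl-4-oxooct-7-en-1-yl]-5-ethenyl-2-oxo-2,5-dihydrofuran-3-yl}methyl acetate
Conditions: Zn dust (activated, excess), AcOH–THF–H2O (3:1:1), 23 → 40 °C
Reagents that add atoms: none
Why: Zinc in acetic acid cleaves the N–O bond of the alkoxyamine reductively; near room temperature the α-acetoxy ketone, the allylic acetate and the butenolide are not expected to be reduced.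

Step 14
Reactants: 17 {(5R)-4-[(1S,3R)-3-acetoxy-1-hydroxy-3,7-dimethyl-4-oxooct-7-en-1-yl]-5-ethenyl-2-oxo-2,5-dihydrofuran-3-yl}methyl acetate
Product: 18 [(4S,6R,10Z,11aR)-6-acetoxy-4-hydroxy-6,10-dimethyl-2,7-dioxo-2,4,5,6,7,8,9,11a-octahydrocyclodeca[b]furan-3-yl]methyl acetate
Conditions: second-generation Hoveyda–Grubbs catalyst (10 mol%, two portions), 1,4-benzoquinone (20 mol%), toluene (1 mM), 80 °C
Reagents that add atoms: none
Why: Ring-closing metathesis, in which the ruthenium carbene loads at the monosubstituted vinyl group and closes onto the 1,1-disubstituted alkene at high dilution; the ten-membered ring fused to the planar butenolide should accommodate only the Z (cis) trisubstituted C4=C5 alkene, and benzoquinone suppresses isomerisation of the γ-vinyl lactone by ruthenium hydrides.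

Step 15
Reactants: 18 [(4S,6R,10Z,11aR)-6-acetoxy-4-hydroxy-6,10-dimethyl-2,7-dioxo-2,4,5,6,7,8,9,11a-octahydrocyclodeca[b]furan-3-yl]methyl acetate
Product: 19 [(4S,6R,10Z,11aR)-6-acetoxy-6,10-dimethyl-4-(2-methylprop-2-enoyloxy)-2,7-dioxo-2,4,5,6,7,8,9,11a-octahydrocyclodeca[b]furan-3-yl]methyl acetate (CNP0115165.2)
Conditions: methacrylic anhydride (2 equiv), DMAP (0.2 equiv), Et3N (3 equiv), CH2Cl2, 0 °C
Reagents that add atoms: methacrylic anhydride C=C(C)C(=O)OC(=O)C(C)=C
Why: DMAP-catalysed acylation of the only free hydroxyl group (C8); migration of the lactone to O8 is geometrically excluded for the C7=C11 butenolide, and the low temperature should protect C6 from epimerisation.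

Compound list
1 | (R)-(−)-linalool, (3R)-3,7-dimethylocta-1,6-dien-3-ol | C=C[C@](C)(O)CCC=C(C)C | starting material
2 | (2R)-6-methyl-2-(oxiran-2-yl)hept-5-en-2-ol (both oxirane epimers) | C1OC1[C@](C)(O)CCC=C(C)C | intermediate
3 | (6R)-2,6,10-trimethylundeca-1,9-diene-5,6-diol (both C5 epimers) | C=C(C)CCC(O)[C@](C)(O)CCC=C(C)C | intermediate
4 | (6R)-6-hydroxy-2,6,10-trimethylundeca-1,9-dien-5-one | C=C(C)CCC(=O)[C@](C)(O)CCC=C(C)C | intermediate
5 | (6R)-2,6,10-trimethyl-5-oxoundeca-1,9-dien-6-yl acetate | C=C(C)CCC(=O)[C@](C)(OC(C)=O)CCC=C(C)C | intermediate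
6 | (3R)-1-(5,5-dimethyl-1,2,4-trioxolan-3-yl)-3,7-dimethyl-4-oxooct-7-en-3-yl acetate (ozonide, not isolated) | C=C(C)CCC(=O)[C@](C)(OC(C)=O)CCC1OOC(C)(C)O1 | intermediate
7 | (4R)-4,8-dimethyl-1,5-dioxonon-8-en-4-yl acetate | C=C(C)CCC(=O)[C@](C)(OC(C)=O)CCC=O | intermediate
8 | (2S,4R)-4,8-dimethyl-1,5-dioxo-2-[(2,2,6,6-tetramethylpiperidin-1-yl)oxy]non-8-en-4-yl acetate | C=C(C)CCC(=O)[C@](C)(OC(C)=O)C[C@H](ON1C(C)(C)CCCC1(C)C)C=O | intermediate
9 | (3S,4S,5S,7R)-3-chloro-4-hydroxy-7,11-dimethyl-8-oxo-5-[(2,2,6,6-tetramethylpiperidin-1-yl)oxy]dodeca-1,11-dien-7-yl acetate | C=C[C@H](Cl)[C@@H](O)[C@@H](ON1C(C)(C)CCCC1(C)C)C[C@@](C)(OC(C)=O)C(=O)CCC(C)=C | intermediate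
10 | (3S,5S,7R)-3-chloro-7,11-dimethyl-4,8-dioxo-5-[(2,2,6,6-tetramethylpiperidin-1-yl)oxy]dodeca-1,11-dien-7-yl acetate | C=C[C@H](Cl)C(=O)[C@@H](ON1C(C)(C)CCCC1(C)C)C[C@@](C)(OC(C)=O)C(=O)CCC(C)=C | intermediate
11 | tert-butyl 2-(diethoxyphosphoryl)acetate | CCOP(=O)(OCC)CC(=O)OC(C)(C)C | starting material
12 | tert-butyl 2-(diethoxyphosphoryl)-3-hydroxypropanoate (racemic) | CCOP(=O)(OCC)C(CO)C(=O)OC(C)(C)C | intermediate
13 | tert-butyl 3-acetoxy-2-(diethoxyphosphoryl)propanoate (racemic) | CCOP(=O)(OCC)C(COC(C)=O)C(=O)OC(C)(C)C | intermediate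
14 | 3-acetoxy-2-(diethoxyphosphoryl)propanoic acid (racemic) | CCOP(=O)(OCC)C(COC(C)=O)C(=O)O | intermediate
15 | (3R,5S,7R)-7-acetoxy-7,11-dimethyl-4,8-dioxo-5-[(2,2,6,6-tetramethylpiperidin-1-yl)oxy]dodeca-1,11-dien-3-yl 3-acetoxy-2-(diethoxyphosphoryl)propanoate (not isolated) | C=C[C@@H](OC(=O)C(COC(C)=O)P(=O)(OCC)OCC)C(=O)[C@@H](ON1C(C)(C)CCCC1(C)C)C[C@@](C)(OC(C)=O)C(=O)CCC(C)=C | intermediate
16 | {(5R)-4-[(1S,3R)-3-acetoxy-3,7-dimethyl-4-oxo-1-[(2,2,6,6-tetramethylpiperidin-1-yl)oxy]oct-7-en-1-yl]-5-ethenyl-2-oxo-2,5-dihydrofuran-3-yl}methyl acetate | C=C[C@H]1OC(=O)C(COC(C)=O)=C1[C@@H](ON2C(C)(C)CCCC2(C)C)C[C@@](C)(OC(C)=O)C(=O)CCC(C)=C | intermediate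
17 | {(5R)-4-[(1S,3R)-3-acetoxy-1-hydroxy-3,7-dimethyl-4-oxooct-7-en-1-yl]-5-ethenyl-2-oxo-2,5-dihydrofuran-3-yl}methyl acetate | C=C[C@H]1OC(=O)C(COC(C)=O)=C1[C@@H](O)C[C@@](C)(OC(C)=O)C(=O)CCC(C)=C | intermediate
18 | [(4S,6R,10Z,11aR)-6-acetoxy-4-hydroxy-6,10-dimethyl-2,7-dioxo-2,4,5,6,7,8,9,11a-octahydrocyclodeca[b]furan-3-yl]methyl acetate | O[C@H]1C[C@@](C)(OC(C)=O)C(=O)CC/C(C)=C\[C@H]2OC(=O)C(COC(C)=O)=C12 | intermediate
19 | [(4S,6R,10Z,11aR)-6-acetoxy-6,10-dimethyl-4-(2-methylprop-2-enoyloxy)-2,7-dioxo-2,4,5,6,7,8,9,11a-octahydrocyclodeca[b]furan-3-yl]methyl acetate (CNP0115165.2) | C=C(C)C(=O)O[C@H]1C[C@@](C)(OC(C)=O)C(=O)CC/C(C)=C\[C@H]2OC(=O)C(COC(C)=O)=C12 | target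

Total step count: 15. Longest linear sequence: 12 (steps 1–8 and 12–15).

Steps most likely to fail

Step 12. The C11 carbanion may lose acetate from C13 without recapture (the phosphonoacrylate ester then polymerises or is taken by other nucleophiles), olefination of the hindered C7 ketone may be slow, and the α-acyloxy β,γ-unsaturated ketone may enolise toward conjugation before it closes. The fallback sets out from 12 and removes the leaving group from C13 during the annulation. Acidolysis of 12 (CF3CO2H, CH2Cl2) should give 2-(diethoxyphosphoryl)-3-hydroxypropanoic acid F1. Its cesium salt alkylates 10 under the conditions of step 12 to give (3R,5S,7R)-7-acetoxy-7,11-dimethyl-4,8-dioxo-5-[(2,2,6,6-tetramethylpiperidin-1-yl)oxy]dodeca-1,11-dien-3-yl 2-(diethoxyphosphoryl)-3-hydroxypropanoate F2, which is not isolated. β-Hydroxy phosphonate carbanions of this kind are known olefination partners (formaldehyde route to α-(hydroxymethyl)acrylates), and F2 should close with LiCl/i-Pr2NEt to (1S,3R)-1-[(2R)-2-ethenyl-4-(hydroxymethyl)-5-oxo-2,5-dihydrofuran-3-yl]-3,7-dimethyl-4-oxo-1-[(2,2,6,6-tetramethylpiperidin-1-yl)oxy]oct-7-en-3-yl acetate F3. Acetylation of the primary alcohol (Ac2O, pyridine, 0 °C) comes back to the route at 16.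

Step 14. Oligomerisation through the monosubstituted vinyl group and isomerisation of the γ-vinyl lactone may outpace closure onto the 1,1-disubstituted alkene. The fallback sets out from 9 and inverts the order of the two ring formations, closing the carbocycle on the non-conjugated chlorohydrin, where there is no lactone to isomerise. Ring-closing metathesis of 9 (same catalyst, toluene, 1 mM, 80 °C) should give (1R,3S,4S,5S,6Z)-5-chloro-4-hydroxy-1,7-dimethyl-10-oxo-3-[(2,2,6,6-tetramethylpiperidin-1-yl)oxy]cyclodec-6-en-1-yl acetate F4. Dess–Martin oxidation then gives (1R,3S,5S,6Z)-5-chloro-1,7-dimethyl-4,10-dioxo-3-[(2,2,6,6-tetramethylpiperidin-1-yl)oxy]cyclodec-6-en-1-yl acetate F5. Annulation with 14 as in step 12 passes through (1R,2Z,7R,9S)-7-acetoxy-3,7-dimethyl-6,10-dioxo-9-[(2,2,6,6-tetramethylpiperidin-1-yl)oxy]cyclodec-2-en-1-yl 3-acetoxy-2-(diethoxyphosphoryl)propanoate F6 (not isolated) to [(4S,6R,10Z,11aR)-6-acetoxy-6,10-dimethyl-2,7-dioxo-4-[(2,2,6,6-tetramethylpiperidin-1-yl)oxy]-2,4,5,6,7,8,9,11a-octahydrocyclodeca[b]furan-3-yl]methyl acetate F7. Zn/AcOH cleavage of the N–O bond comes back to the route at 18.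

Step 7. Facial selectivity may erode if the reagent and the α-oxy stereocenter are mismatched, and the chlorohydrin may be lost to epoxide formation on work-up. The fallback sets out from 8 and replaces chloride by a protected hydroxyl group that is later activated in the flask. (Z)-γ-(Methoxymethoxy)allyldiisopinocampheylborane (allyl methoxymethyl ether, s-BuLi, (+)-Ipc2BOMe, BF3·OEt2, −78 °C) should give (3S,4R,5S,7R)-4-hydroxy-3-(methoxymethoxy)-7,11-dimethyl-8-oxo-5-[(2,2,6,6-tetramethylpiperidin-1-yl)oxy]dodeca-1,11-dien-7-yl acetate F8. Dess–Martin oxidation gives (3S,5S,7R)-3-(methoxymethoxy)-7,11-dimethyl-4,8-dioxo-5-[(2,2,6,6-tetramethylpiperidin-1-yl)oxy]dodeca-1,11-dien-7-yl acetate F9, and Me2BBr (CH2Cl2, −78 °C) removes the acetal to give (3S,5S,7R)-3-hydroxy-7,11-dimethyl-4,8-dioxo-5-[(2,2,6,6-tetramethylpiperidin-1-yl)oxy]dodeca-1,11-dien-7-yl acetate F10. Mitsunobu esterification with 14 (PPh3, DIAD, THF, 0 °C) inverts C6 and gives 15, which is closed with LiCl/i-Pr2NEt as in step 12, coming back to the route at 16.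

Further compounds
F1 | step 12 | 2-(diethoxyphosphoryl)-3-hydroxypropanoic acid (racemic) | CCOP(=O)(OCC)C(CO)C(=O)O
F2 | step 12 | (3R,5S,7R)-7-acetoxy-7,11-dimethyl-4,8-dioxo-5-[(2,2,6,6-tetramethylpiperidin-1-yl)oxy]dodeca-1,11-dien-3-yl 2-(diethoxyphosphoryl)-3-hydroxypropanoate (not isolated) | C=C[C@@H](OC(=O)C(CO)P(=O)(OCC)OCC)C(=O)[C@@H](ON1C(C)(C)CCCC1(C)C)C[C@@](C)(OC(C)=O)C(=O)CCC(C)=C
F3 | step 12 | (1S,3R)-1-[(2R)-2-ethenyl-4-(hydroxymethyl)-5-oxo-2,5-dihydrofuran-3-yl]-3,7-dimethyl-4-oxo-1-[(2,2,6,6-tetramethylpiperidin-1-yl)oxy]oct-7-en-3-yl acetate | C=C[C@H]1OC(=O)C(CO)=C1[C@@H](ON2C(C)(C)CCCC2(C)C)C[C@@](C)(OC(C)=O)C(=O)CCC(C)=C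
F4 | step 14 | (1R,3S,4S,5S,6Z)-5-chloro-4-hydroxy-1,7-dimethyl-10-oxo-3-[(2,2,6,6-tetramethylpiperidin-1-yl)oxy]cyclodec-6-en-1-yl acetate | O[C@H]1[C@@H](ON2C(C)(C)CCCC2(C)C)C[C@@](C)(OC(C)=O)C(=O)CC/C(C)=C\[C@@H]1Cl
F5 | step 14 | (1R,3S,5S,6Z)-5-chloro-1,7-dimethyl-4,10-dioxo-3-[(2,2,6,6-tetramethylpiperidin-1-yl)oxy]cyclodec-6-en-1-yl acetate | O=C1[C@@H](ON2C(C)(C)CCCC2(C)C)C[C@@](C)(OC(C)=O)C(=O)CC/C(C)=C\[C@@H]1Cl
F6 | step 14 | (1R,2Z,7R,9S)-7-acetoxy-3,7-dimethyl-6,10-dioxo-9-[(2,2,6,6-tetramethylpiperidin-1-yl)oxy]cyclodec-2-en-1-yl 3-acetoxy-2-(diethoxyphosphoryl)propanoate (not isolated) | O=C1[C@@H](ON2C(C)(C)CCCC2(C)C)C[C@@](C)(OC(C)=O)C(=O)CC/C(C)=C\[C@H]1OC(=O)C(COC(C)=O)P(=O)(OCC)OCC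
F7 | step 14 | [(4S,6R,10Z,11aR)-6-acetoxy-6,10-dimethyl-2,7-dioxo-4-[(2,2,6,6-tetramethylpiperidin-1-yl)oxy]-2,4,5,6,7,8,9,11a-octahydrocyclodeca[b]furan-3-yl]methyl acetate | CC1(C)CCCC(C)(C)N1O[C@H]2C[C@@](C)(OC(C)=O)C(=O)CC/C(C)=C\[C@H]3OC(=O)C(COC(C)=O)=C23
F8 | step 7 | (3S,4R,5S,7R)-4-hydroxy-3-(methoxymethoxy)-7,11-dimethyl-8-oxo-5-[(2,2,6,6-tetramethylpiperidin-1-yl)oxy]dodeca-1,11-dien-7-yl acetate | C=C[C@H](OCOC)[C@@H](O)[C@@H](ON1C(C)(C)CCCC1(C)C)C[C@@](C)(OC(C)=O)C(=O)CCC(C)=C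
F9 | step 7 | (3S,5S,7R)-3-(methoxymethoxy)-7,11-dimethyl-4,8-dioxo-5-[(2,2,6,6-tetramethylpiperidin-1-yl)oxy]dodeca-1,11-dien-7-yl acetate | C=C[C@H](OCOC)C(=O)[C@@H](ON1C(C)(C)CCCC1(C)C)C[C@@](C)(OC(C)=O)C(=O)CCC(C)=C
F10 | step 7 | (3S,5S,7R)-3-hydroxy-7,11-dimethyl-4,8-dioxo-5-[(2,2,6,6-tetramethylpiperidin-1-yl)oxy]dodeca-1,11-dien-7-yl acetate | C=C[C@H](O)C(=O)[C@@H](ON1C(C)(C)CCCC1(C)C)C[C@@](C)(OC(C)=O)C(=O)CCC(C)=C
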